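**Remark on the chemistry (assumption):** the target has no stereogenic centre, so "single enantiomer" is read as the single geometric isomer drawn, with the five stereodefined chain olefins (C2′, C6′, C10′, C14′, C18′) all E.

Atom labels used below: ring C1–C6 as in the quinone (C1=O, C2–OMe, C4=O, C6–chain); chain C1′–C24′ counted from the ring. "All-E hexaprenyl" = (2E,6E,10E,14E,18E)-3,7,11,15,19,23-hexamethyltetracosa-2,6,10,14,18,22-hexaen-1-yl.

## Analysis of the target

- The target 9 is a cyclohexa-2,5-diene-1,4-dione that carries OMe on C2 and a C30 chain on C6. Both substituents flank the C1 carbonyl; C3–H and C5–H flank the C4 carbonyl.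
- The chain is six isoprene units joined head to tail, with five trisubstituted E olefins and a terminal isopropylidene group at C22′.
- The five E olefins are the only stereochemical elements. They are remote from each other and cannot control one another, so each must be bought or made with its own geometry.
- Sensitive groups: the quinone (electrophilic, easily reduced, unstable to base), the C1′ methylene (allylic and attached to the ring), and the acid-sensitive polyene (cation–olefin cyclisation, chromanol formation at the hydroquinone stage).
- Every allylic CH2–X unit loses position or geometry as soon as a free allyl cation, allyl radical or equilibrating allyl metal is formed.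
- The first difficulty is the 2,6-pattern. The ring has three free CH positions, and uncatalysed nucleophiles attack C5 (conjugate to the more electrophilic C1=O), which gives the 2,5-isomer.
- The second difficulty is the head-to-tail C12′–C13′ link, which joins two allylic carbons that are both electrophiles by nature.
- The handle the route uses: O4=C4–C3=C2–OMe is a vinylogous ester, whereas O1=C1 is only cross-conjugated, so the two carbonyls differ in Lewis basicity.

## Retrosynthetic reasoning

**C6–C1′ (key disconnection).** 9 is cut between ring carbon C6 and chain carbon C1′, at the quinone oxidation level, into the unfunctionalised quinone 7 and the allylstannane 6. This reverses the usual polarity: the ring is the electrophile and the chain the nucleophile. What is gained is that no aryl halide, no phenol protection and no late oxidative unmasking are needed. The forward reaction must place the chain on C6 and not on C5 or C3, keep C1′ as the point of attachment, keep the 2′E olefin, and then return the hydroquinone 8 to the quinone in the same operation.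

**C1′–Sn.** 6 comes from the allylic chloride 5 by displacement with a stannyl anion. The cut is made here because the chloride is the group that the chain assembly leaves at C1′ anyway. The forward step must be an SN2 reaction without allylic transposition.

**C12′–C13′.** 5 is cut in the middle into two C15 pieces that both derive from the commercial chloride 1: the dihalide 3 and the allyl-barium derivative 4. This cut is chosen because it is the only one that makes both halves the same E,E-configured stock compound; four of the five E olefins are then bought. Both carbons are allylic electrophiles, so one is umpoled as 4. The forward reaction must join C-α to C-α′, keep all geometries, and displace the bromide of 3 while leaving its chloride untouched, so that the chain needs no protecting group.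

**C12′–Br and C12′–O.** 3 comes from the alcohol 2 by a phosphine/tetrahalomethane bromination, and 2 from 1 by selenium-mediated allylic oxidation of the E-methyl group of the terminal isopropylidene. This oxidation creates the fifth stereodefined olefin (C10′=C11′) as the E isomer. The forward steps must spare the allylic chloride.

## Alternatives that were turned down

**Alternative 1:** the textbook route. Cut C6–C1′ with the ring as nucleophile and the chain as electrophile.
- Forward key step: the aryl bromide A1 (1-bromo-2,3,5-trimethoxybenzene) is lithiated, transmetalated to copper and alkylated with all-E hexaprenyl bromide A2 to give the arene A3. Cerium(IV) oxidative demethylation of A3 would give 9.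
- Turned down because A1 is not a stock compound and three O-methyl groups are put on only to be destroyed.
- The final oxidation of a 1,2,4-trimethoxyarene must choose between the para-quinone and the ortho-quinone, and it exposes six olefins and the C1′ methylene to a one-electron oxidant.
- A2 needs the usual sulfone-mediated chain union with protection and deprotection of the chain terminus, so the route runs to about ten steps.
- The ring is handled as a protected arene although the target ring is itself an electrophile with two different carbonyls. The protecting-group-free variant of this disconnection is kept only as the fallback of the key step.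

**Alternative 2:** cut C1′–C2′ and C3′–CH3.
- Forward key step: zirconium-catalysed methylalumination of the terminal enyne A5 would create the C2′=C3′ olefin (syn addition, E) and the C3′ methyl branch. Nickel(0)-catalysed coupling of the alkenylalane with the benzylic chloride A4 would then form C1′–C2′ and give the protected phenol A6, followed by deprotection and para-oxidation.
- Turned down because the precursor is not simpler. A5 still contains four of the five E olefins and the C12′–C13′ link, so it needs 5 plus a propargylation and a desilylation.
- The alkyne C–H of A5 is not compatible with the allyl-barium union.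
- A4 costs three steps from a commercial salicylaldehyde and brings a phenol protecting group.
- The key step would make one olefin that can be bought, at a total of at least ten steps.

**Alternative 3:** build the quinone ring last.
- Forward key step: the lithium acetylide of the skipped enyne A8 (from 5 and an ethynyl nucleophile) is added to the cyclobutenedione A7 (3-methoxycyclobut-3-ene-1,2-dione). The adduct A9 is heated, so that electrocyclic opening to an alkynyl(vinyl)ketene and ring closure give a quinone.
- Turned down because the regiochemistry is wrong by construction. The acetylide adds to the more electrophilic carbonyl of A7, the one next to the methoxy-bearing carbon; the other carbonyl is a vinylogous ester.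
- In the ring expansion the chain-bearing alkyne carbon bonds to the ketene carbon, so the chain ends up beside the carbonyl remote from OMe. The product would be the 2,5-isomer A10, not 9.
- The route also needs 5 anyway, A7 is not a stock compound, and a hexaene with a propargylic/allylic C1′ methylene would be heated to about 140 °C.

Key step: step 5

## Route

Step 1
Reactants: 1 (2E,6E)-1-chloro-3,7,11-trimethyldodeca-2,6,10-triene ((2E,6E)-farnesyl chloride)
Product: 2 (2E,6E,10E)-12-chloro-2,6,10-trimethyldodeca-2,6,10-trien-1-ol
Conditions: SeO2 (0.3 equiv), t-BuOOH (5.5 M in decane, 3 equiv), salicylic acid (0.1 equiv), CH2Cl2, 0 °C → rt, stopped before full conversion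
Reagents that add atoms: selenium dioxide, O=[Se]=O (catalytic oxygen carrier); tert-butyl hydroperoxide, CC(C)(C)OO (terminal oxygen source)
Why: Catalytic selenium dioxide allylic oxidation (Riley-type; ene reaction then [2,3]-sigmatropic shift): the terminal isopropylidene is the most electron-rich and least hindered olefin, and the 2,3-olefin is deactivated by the allylic chlorine. The ene/[2,3] sequence puts oxygen on the E-methyl group, so the new trisubstituted olefin is E; anhydrous hydroperoxide is used to spare the allylic chloride.

Step 2
Reactants: 2 (2E,6E,10E)-12-chloro-2,6,10-trimethyldodeca-2,6,10-trien-1-ol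
Product: 3 (2E,6E,10E)-1-bromo-12-chloro-2,6,10-trimethyldodeca-2,6,10-triene
Conditions: CBr4, PPh3, CH2Cl2, −30 → 0 °C
Reagents that add atoms: carbon tetrabromide, BrC(Br)(Br)Br
Why: Appel reaction: bromide displaces the alkoxyphosphonium group at the primary carbon (SN2) without allylic transposition. At 0 °C or below and without excess halide salt the allylic chloride should not exchange.

Step 3
Reactants: 1 (2E,6E)-farnesyl chloride; 3 (2E,6E,10E)-1-bromo-12-chloro-2,6,10-trimethyldodeca-2,6,10-triene
Product: 5 (2E,6E,10E,14E,18E)-1-chloro-3,7,11,15,19,23-hexamethyltetracosa-2,6,10,14,18,22-hexaene (all-E hexaprenyl chloride), via farnesylbarium chloride 4 (not isolated)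
Conditions: active Ba [BaI2, Li, biphenyl, THF, rt]; 1 (slight excess over Ba), THF, −78 °C, 30 min; then 3, −78 °C
Reagents that add atoms: none
Why: Allylbarium cross-coupling, a union of two allylic electrophiles by polarity reversal: the allylbarium made from an allylic chloride keeps its position and E geometry at −78 °C and attacks an allylic bromide carbon-α to carbon-α′. Bromide should be displaced much faster than chloride (1 itself is turned into 4 at −78 °C without self-coupling), so the C1 chloride of 3 survives as the handle for step 4.

Step 4
Reactants: 5 all-E hexaprenyl chloride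
Product: 6 tributyl[(2E,6E,10E,14E,18E)-3,7,11,15,19,23-hexamethyltetracosa-2,6,10,14,18,22-hexaen-1-yl]stannane
Conditions: Bu3SnLi [Bu3SnH, LDA, THF, 0 °C]; 5, THF, −78 → −40 °C
Reagents that add atoms: tributyltin hydride, CCCC[SnH](CCCC)CCCC (used as its lithium derivative)
Why: SN2 displacement of the primary allylic chloride by the stannyl anion at low temperature; it should give the primary allylstannane with the 2E olefin untouched, as is known for polyprenyl halides.

Step 5
Reactants: 6 tributyl(all-E hexaprenyl)stannane; 7 2-methoxycyclohexa-2,5-diene-1,4-dione (2-methoxy-1,4-benzoquinone)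
Product: 9 2-methoxy-6-[(2E,6E,10E,14E,18E)-3,7,11,15,19,23-hexamethyltetracosa-2,6,10,14,18,22-hexaen-1-yl]cyclohexa-2,5-diene-1,4-dione, via 2-hexaprenyl-6-methoxyhydroquinone 8 (not isolated)
Conditions: 7 (1.3 equiv), BF3·OEt2 (2 equiv), CH2Cl2, −78 °C; 6, −78 → −40 °C; aq. NaHCO3; crude in Et2O, Ag2O, rt
Reagents that add atoms: none
Why: Lewis-acid-mediated allylation of a quinone by an allylstannane, the reaction type known for joining polyprenylstannanes to quinones under boron trifluoride, applied here to the unsymmetrical quinone 7. Monodentate BF3 should bind O4, the more basic oxygen, because C4=O is the carbonyl of the vinylogous ester O4=C4–C3=C2–OMe while O1=C1 is only cross-conjugated; C4=O is also the unhindered carbonyl. The stannane then attacks this activated half of the quinone, either directly at C6 (β to C4=O through C5=C6) or by 1,2-addition at C4 through C3′ followed by a [3,3] shift that reconnects C1′ to C6. The other β-position, C2, is blocked by OMe and cannot aromatise, so both pathways converge on the C6–C1′ bond, and loss of the C6 proton gives hydroquinone 8. Silver(I) oxide then oxidises 8 to 9. The step closes no ring and creates no stereocentre. It needs C6 rather than C5 (secured by a non-chelating Lewis acid; a chelating titanium or tin halide would bridge O1 and OMe and send the chain to C5), linear C1′ attachment with the 2′E olefin intact (the known outcome for γ,γ-disubstituted allylstannanes at −78 °C), and survival of the other olefins (low temperature, basic quench before warming).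

## Compound list

1 | (2E,6E)-1-chloro-3,7,11-trimethyldodeca-2,6,10-triene ((2E,6E)-farnesyl chloride) | ClC/C=C(\C)CC/C=C(\C)CCC=C(C)C | starting material
2 | (2E,6E,10E)-12-chloro-2,6,10-trimethyldodeca-2,6,10-trien-1-ol | ClC/C=C(\C)CC/C=C(\C)CC/C=C(\C)CO | intermediate
3 | (2E,6E,10E)-1-bromo-12-chloro-2,6,10-trimethyldodeca-2,6,10-triene | ClC/C=C(\C)CC/C=C(\C)CC/C=C(\C)CBr | intermediate
4 | (2E,6E)-farnesylbarium chloride | Cl[Ba]C/C=C(\C)CC/C=C(\C)CCC=C(C)C | intermediate (not isolated)
5 | (2E,6E,10E,14E,18E)-1-chloro-3,7,11,15,19,23-hexamethyltetracosa-2,6,10,14,18,22-hexaene (all-E hexaprenyl chloride) | ClC/C=C(\C)CC/C=C(\C)CC/C=C(\C)CC/C=C(\C)CC/C=C(\C)CCC=C(C)C | intermediate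
6 | tributyl[(2E,6E,10E,14E,18E)-3,7,11,15,19,23-hexamethyltetracosa-2,6,10,14,18,22-hexaen-1-yl]stannane | CCCC[Sn](CCCC)(CCCC)C/C=C(\C)CC/C=C(\C)CC/C=C(\C)CC/C=C(\C)CC/C=C(\C)CCC=C(C)C | intermediate
7 | 2-methoxycyclohexa-2,5-diene-1,4-dione (2-methoxy-1,4-benzoquinone) | COC1=CC(=O)C=CC1=O | starting material
8 | 2-(all-E hexaprenyl)-6-methoxybenzene-1,4-diol | COc1cc(O)cc(C/C=C(\C)CC/C=C(\C)CC/C=C(\C)CC/C=C(\C)CC/C=C(\C)CCC=C(C)C)c1O | intermediate (not isolated)
9 | 2-methoxy-6-[(2E,6E,10E,14E,18E)-3,7,11,15,19,23-hexamethyltetracosa-2,6,10,14,18,22-hexaen-1-yl]cyclohexa-2,5-diene-1,4-dione | COC1=CC(=O)C=C(C/C=C(\C)CC/C=C(\C)CC/C=C(\C)CC/C=C(\C)CC/C=C(\C)CCC=C(C)C)C1=O | target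

## Step count and least certain steps

Total step count: 5. Longest linear sequence: 5 steps (1 → 2 → 3 → 5 → 6 → 9); 1 enters twice and 7 is bought.

**Step 5 (key step).**
- What may go wrong: attack through the O1-bound complex would put the chain on C5. Ipso attack at C2 with loss of methoxide is also possible.
- The 2′E geometry could erode if the bond forms through the 1,2-adduct and a [3,3] shift.
- The hydroquinone could cyclise onto the 2′-olefin under acid (chromanol formation) if the mixture warms before the quench.
- Fallback, from 5 back to 9: 2-bromo-6-methoxyphenol (commercial) is treated with n-BuLi (2.1 equiv, THF, −78 → 0 °C) to give lithium 2-lithio-6-methoxyphenolate F1. After transmetalation with CuBr·SMe2, F1 is alkylated by 5 at its primary allylic carbon (SN2, E retained) to give 2-(all-E hexaprenyl)-6-methoxyphenol F2. Oxidation of F2 with O2 and catalytic Co(salen) in DMF introduces the C4 oxygen para to the phenol and returns to the route at 9. Here the ring position is fixed by the bromine and not by the Lewis acid.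

**Step 3.**
- What may go wrong: chemoselectivity may be lost, with a second displacement at the C1 chloride giving a C45 by-product. Halogen–metal exchange between 4 and 3 would lead to homodimers. α/γ selectivity or geometry would erode if the allylbarium warms.
- Fallback, from 2 back to 5: potassium acetate in DMF replaces the allylic chloride of 2 to give (2E,6E,10E)-12-hydroxy-3,7,11-trimethyldodeca-2,6,10-trien-1-yl acetate F3, and an Appel bromination gives the bromo acetate F4. (2E,6E)-Farnesyl p-tolyl sulfone F5 (from 1 and sodium p-toluenesulfinate in DMF) is deprotonated with n-BuLi (THF/DMPU, −78 °C) and alkylated by F4 at the bromide to give the C30 sulfonyl acetate F6 (racemic at C13′). LiBHEt3 (THF, 0 °C) first cleaves the acetate and then, after addition of catalytic PdCl2(dppp), removes the allylic sulfonyl group with hydride delivery to C13′, giving all-E hexaprenol F7. MsCl, LiCl and 2,4,6-collidine in DMF at 0 °C convert F7 into 5, where the route is rejoined.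

**Step 1.**
- What may go wrong: the allylic chloride may undergo solvolysis or peroxide substitution during the slow oxidation. Over-oxidation to the enal and competing oxidation at internal allylic positions (C4′- or C8′-type methylenes) are also likely.
- Fallback, from 1 back to 5: potassium acetate in DMF converts 1 into (2E,6E)-farnesyl acetate F8, a well-behaved substrate class for this oxidation. SeO2/t-BuOOH then gives F3, which is carried through F4, F6 and F7 as described for step 3 and rejoins the route at 5.

**Step 4.**
- What may go wrong: single-electron transfer from the stannyl anion would cause reductive dimerisation. Partial SN2′ attack would give the tertiary stannane, and the 2′ geometry could be lost.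
- Fallback, from 5 back to 6: the polarity is reversed. Active barium at −78 °C converts 5 into all-E hexaprenylbarium chloride F9, which is captured at its α-carbon by tributyltin chloride at −78 °C to give 6.

## Further compounds

F1 | step 5 | lithium 2-lithio-6-methoxyphenolate | COc1cccc([Li])c1O[Li]
F2 | step 5 | 2-[(2E,6E,10E,14E,18E)-3,7,11,15,19,23-hexamethyltetracosa-2,6,10,14,18,22-hexaen-1-yl]-6-methoxyphenol | COc1cccc(C/C=C(\C)CC/C=C(\C)CC/C=C(\C)CC/C=C(\C)CC/C=C(\C)CCC=C(C)C)c1O
F3 | step 3 | (2E,6E,10E)-12-hydroxy-3,7,11-trimethyldodeca-2,6,10-trien-1-yl acetate | CC(=O)OC/C=C(\C)CC/C=C(\C)CC/C=C(\C)CO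
F4 | step 3 | (2E,6E,10E)-12-bromo-3,7,11-trimethyldodeca-2,6,10-trien-1-yl acetate | CC(=O)OC/C=C(\C)CC/C=C(\C)CC/C=C(\C)CBr
F5 | step 3 | (2E,6E)-farnesyl p-tolyl sulfone | Cc1ccc(cc1)S(=O)(=O)C/C=C(\C)CC/C=C(\C)CCC=C(C)C
F6 | step 3 | (2E,6E,10E,14E,18E)-3,7,11,15,19,23-hexamethyl-13-(p-tolylsulfonyl)tetracosa-2,6,10,14,18,22-hexaen-1-yl acetate (racemic at C13) | CC(=O)OC/C=C(\C)CC/C=C(\C)CC/C=C(\C)CC(/C=C(\C)CC/C=C(\C)CCC=C(C)C)S(=O)(=O)c1ccc(C)cc1
F7 | step 3 | (2E,6E,10E,14E,18E)-3,7,11,15,19,23-hexamethyltetracosa-2,6,10,14,18,22-hexaen-1-ol (all-E hexaprenol) | OC/C=C(\C)CC/C=C(\C)CC/C=C(\C)CC/C=C(\C)CC/C=C(\C)CCC=C(C)C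
F8 | step 1 | (2E,6E)-farnesyl acetate | CC(=O)OC/C=C(\C)CC/C=C(\C)CCC=C(C)C
F9 | step 4 | all-E hexaprenylbarium chloride | Cl[Ba]C/C=C(\C)CC/C=C(\C)CC/C=C(\C)CC/C=C(\C)CC/C=C(\C)CCC=C(C)C
A1 | alternative 1 | 1-bromo-2,3,5-trimethoxybenzene | COc1cc(Br)c(OC)c(OC)c1
A2 | alternative 1 | (2E,6E,10E,14E,18E)-1-bromo-3,7,11,15,19,23-hexamethyltetracosa-2,6,10,14,18,22-hexaene | BrC/C=C(\C)CC/C=C(\C)CC/C=C(\C)CC/C=C(\C)CC/C=C(\C)CCC=C(C)C
A3 | alternative 1 | 1-(all-E hexaprenyl)-2,3,5-trimethoxybenzene | COc1cc(C/C=C(\C)CC/C=C(\C)CC/C=C(\C)CC/C=C(\C)CC/C=C(\C)CCC=C(C)C)c(OC)c(OC)c1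
A4 | alternative 2 | 1-(chloromethyl)-3-methoxy-2-(methoxymethoxy)benzene | COCOc1c(CCl)cccc1OC
A5 | alternative 2 | (5E,9E,13E,17E)-6,10,14,18,22-pentamethyltricosa-5,9,13,17,21-pentaen-1-yne | C#CCC/C=C(\C)CC/C=C(\C)CC/C=C(\C)CC/C=C(\C)CCC=C(C)C
A6 | alternative 2 | 1-(all-E hexaprenyl)-3-methoxy-2-(methoxymethoxy)benzene | COCOc1c(C/C=C(\C)CC/C=C(\C)CC/C=C(\C)CC/C=C(\C)CC/C=C(\C)CCC=C(C)C)cccc1OC
A7 | alternative 3 | 3-methoxycyclobut-3-ene-1,2-dione | COC1=CC(=O)C1=O
A8 | alternative 3 | (4E,8E,12E,16E,20E)-5,9,13,17,21,25-hexamethylhexacosa-4,8,12,16,20,24-hexaen-1-yne | C#CC/C=C(\C)CC/C=C(\C)CC/C=C(\C)CC/C=C(\C)CC/C=C(\C)CCC=C(C)C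
A9 | alternative 3 | 4-hydroxy-3-methoxy-4-[(4E,8E,12E,16E,20E)-5,9,13,17,21,25-hexamethylhexacosa-4,8,12,16,20,24-hexaen-1-yn-1-yl]cyclobut-2-en-1-one (racemic) | COC1=CC(=O)C1(O)C#CC/C=C(\C)CC/C=C(\C)CC/C=C(\C)CC/C=C(\C)CC/C=C(\C)CCC=C(C)C
A10 | alternative 3 | 2-(all-E hexaprenyl)-5-methoxycyclohexa-2,5-diene-1,4-dione | COC1=CC(=O)C(C/C=C(\C)CC/C=C(\C)CC/C=C(\C)CC/C=C(\C)CC/C=C(\C)CCC=C(C)C)=CC1=O
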